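**Assumption:** the target SMILES has no stereocentres (achiral), so no enantiocontrol is needed. The only stereocentre in the route is a racemic carbinol (compounds 11–15) that is destroyed in the last step. Small reagents (MeI, allyl bromide, NBS and so on) are listed as reagents rather than numbered.

## Retrosynthetic overview
1. The 15-membered ketone comes from a macrocyclic hydroxy-alkene by Swern oxidation and hydrogenation. That alkene is made by ring-closing metathesis (RCM) of a diaryl ether carrying an aryl-allyl group on one ring and a homoallylic alcohol on the other.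
2. The diaryl ether is formed by Chan–Lam coupling of arylboronic acid **12** (ring A plus its side chain) with the hindered phenol **6** (ring B plus its allyl group).
3. Phenol **6** is made from catechol by ortho-formylation, regioselective O-allylation and O-methylation, Baeyer–Villiger (Dakin-type) conversion of CHO to OH, and Claisen rearrangement.
4. Boronic acid **12** is made from 4-iodophenol by bromination, O-methylation, Heck reaction with allyl alcohol to the aldehyde, Barbier allylation, and Miyaura borylation.
5. Both benzene rings are present in the starting materials. The diaryl ether C–O bond forms first (Chan–Lam), then the macrocycle closes (RCM).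

## Route

**Step 1**
Reactants: 1 catechol
Product: 2 2,3-dihydroxybenzaldehyde
Conditions: (CH2O)n, MgCl2, Et3N, MeCN, reflux
Reagents that add atoms: paraformaldehyde, C=O
Why: Casnati–Skattebøl ortho-formylation proceeds through a magnesium phenoxide and delivers CHO ortho to one OH.

**Step 2**
Reactants: 2
Product: 3 3-(allyloxy)-2-hydroxybenzaldehyde
Conditions: allyl bromide (1.05 equiv), NaHCO3, DMF, 40 °C
Reagents that add atoms: allyl bromide, C=CCBr
Why: Williamson etherification occurs at the free 3-OH because the 2-OH is hydrogen-bonded to the aldehyde and is less nucleophilic.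

**Step 3**
Reactants: 3
Product: 4 3-(allyloxy)-2-methoxybenzaldehyde
Conditions: MeI, K2CO3, DMF, rt
Reagents that add atoms: methyl iodide, CI
Why: Williamson O-methylation of the remaining chelated 2-OH; the allyl ether and aldehyde are untouched.

**Step 4**
Reactants: 4
Product: 5 3-(allyloxy)-2-methoxyphenol
Conditions: mCPBA, NaHCO3, CH2Cl2, 0 °C→rt; then KOH, MeOH/H2O, rt
Reagents that add atoms: mCPBA, O=C(OO)c1cccc(Cl)c1 (its O ends up on the ring carbon)
Why: Baeyer–Villiger (Dakin-type) oxidation of the electron-rich benzaldehyde migrates the aryl group to give an aryl formate, and base hydrolysis releases the phenol. The electron-poor allyl ether alkene is epoxidised far more slowly.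

**Step 5**
Reactants: 5
Product: 6 4-allyl-2-methoxybenzene-1,3-diol
Conditions: PhNEt2, 200 °C (sealed tube or microwave), 2 h
Reagents that add atoms: none
Why: aromatic Claisen [3,3] rearrangement; one ortho position is blocked by OMe, so the allyl group goes to C4, giving the OH/allyl relationship required in ring B.

**Step 6**
Reactants: 7 4-iodophenol
Product: 8 2-bromo-4-iodophenol
Conditions: NBS (1.0 equiv), i-Pr2NH (cat.), CH2Cl2, 0 °C→rt
Reagents that add atoms: NBS, O=C1CCC(=O)N1Br
Why: the OH directs electrophilic bromination to the free ortho position, since the para position is blocked.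

**Step 7**
Reactants: 8
Product: 9 2-bromo-4-iodo-1-methoxybenzene
Conditions: MeI, K2CO3, acetone, reflux
Reagents that add atoms: methyl iodide, CI
Why: O-methylation of the phenol gives the ring A OMe.

**Step 8**
Reactants: 9
Product: 10 3-(3-bromo-4-methoxyphenyl)propanal
Conditions: allyl alcohol, Pd(OAc)2 (3 mol%), n-Bu4NCl, NaHCO3, DMF, 45 °C
Reagents that add atoms: allyl alcohol, C=CCO
Why: Jeffery-type Heck reaction occurs selectively at the more reactive C–I bond, and β-H elimination then isomerises the enol to the 3-arylpropanal, leaving the Ar–Br bond intact.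

**Step 9**
Reactants: 10
Product: 11 1-(3-bromo-4-methoxyphenyl)hex-5-en-3-ol (racemic)
Conditions: allyl bromide, Zn, sat. aq NH4Cl/THF, rt
Reagents that add atoms: allyl bromide, C=CCBr
Why: Barbier allylation of the aldehyde, which is tolerant of the aryl bromide and of enolisable aldehydes. The carbinol centre is racemic and is removed in step 14.

**Step 10**
Reactants: 11
Product: 12 [5-(3-hydroxyhex-5-en-1-yl)-2-methoxyphenyl]boronic acid
Conditions: B2(OH)4, XPhos-Pd-G2 (2 mol%), XPhos, KOAc, EtOH, 80 °C
Reagents that add atoms: tetrahydroxydiboron, OB(O)B(O)O
Why: Pd-catalysed Miyaura borylation converts Ar–Br directly to ArB(OH)2 and tolerates the free alcohol and terminal alkene.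

**Step 11 (late fragment coupling)**
Reactants: 12 and 6
Product: 13 1-{3-[3-hydroxy-2-methoxy-4-(prop-2-en-1-yl)phenoxy]-4-methoxyphenyl}hex-5-en-3-ol
Conditions: Cu(OAc)2 (1.5 equiv), pyridine, 4 Å MS, CH2Cl2, air, rt, 48 h (boronic acid 1.5 equiv)
Reagents that add atoms: none
Why: Chan–Lam O-arylation forms the diaryl ether. It occurs at the less hindered b1-OH of 6, because the other OH is flanked by the allyl group and OMe, and phenols couple much faster than the secondary alcohol.

**Step 12**
Reactants: 13
Product: 14 macrocyclic alkene-alcohol (15-membered ring, E/Z mixture)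
Conditions: Grubbs II (10 mol%), 1,4-benzoquinone (10 mol%), CH2Cl2 (2 mM), 40 °C
Reagents that add atoms: none (ethylene is lost)
Why: ring-closing metathesis joins the two terminal alkenes at high dilution to close the meta/para-bridged ring. Benzoquinone suppresses Ru–H isomerisation of the allylarene.

**Step 13**
Reactants: 14
Product: 15 saturated macrocyclic alcohol
Conditions: H2 (1 atm), 10% Pd/C, EtOAc, rt
Reagents that add atoms: none (H2 only)
Why: catalytic hydrogenation removes the C=C bond and the E/Z ambiguity; the aryl ethers, phenol and non-benzylic alcohol are unaffected.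

**Step 14**
Reactants: 15
Product: 16 juglanin A
Conditions: (COCl)2, DMSO, CH2Cl2, −78 °C; then Et3N, →0 °C
Reagents that add atoms: none
Why: Swern oxidation of the secondary alcohol gives the C5 ketone and removes the only stereocentre; the free hindered phenol is compatible with Swern conditions.

## Compound list
1 | catechol | Oc1ccccc1O | starting material
2 | 2,3-dihydroxybenzaldehyde | O=Cc1cccc(O)c1O | intermediate
3 | 3-(allyloxy)-2-hydroxybenzaldehyde | O=Cc1cccc(OCC=C)c1O | intermediate
4 | 3-(allyloxy)-2-methoxybenzaldehyde | O=Cc1cccc(OCC=C)c1OC | intermediate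
5 | 3-(allyloxy)-2-methoxyphenol | Oc1cccc(OCC=C)c1OC | intermediate
6 | 4-allyl-2-methoxybenzene-1,3-diol | Oc1ccc(CC=C)c(O)c1OC | intermediate
7 | 4-iodophenol | Oc1ccc(I)cc1 | starting material
8 | 2-bromo-4-iodophenol | Oc1ccc(I)cc1Br | intermediate
9 | 2-bromo-4-iodo-1-methoxybenzene | COc1ccc(I)cc1Br | intermediate
10 | 3-(3-bromo-4-methoxyphenyl)propanal | COc1ccc(CCC=O)cc1Br | intermediate
11 | 1-(3-bromo-4-methoxyphenyl)hex-5-en-3-ol (racemic) | COc1ccc(CCC(O)CC=C)cc1Br | intermediate
12 | [5-(3-hydroxyhex-5-en-1-yl)-2-methoxyphenyl]boronic acid (racemic) | COc1ccc(CCC(O)CC=C)cc1B(O)O | intermediate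
13 | diaryl ether bis-alkene (racemic carbinol) | COc1ccc(CCC(O)CC=C)cc1Oc1ccc(CC=C)c(O)c1OC | intermediate
14 | macrocyclic alkene-alcohol (E/Z, racemic) | COc1ccc2cc1Oc1ccc(c(O)c1OC)CC=CCC(O)CC2 | intermediate
15 | saturated macrocyclic alcohol (racemic) | COc1ccc2cc1Oc1ccc(c(O)c1OC)CCCCC(O)CC2 | intermediate
16 | juglanin A (achiral) | COc1ccc2cc1Oc1ccc(c(O)c1OC)CCCCC(=O)CC2 | target

**Total steps:** 14. **Longest linear sequence:** 9 (steps 1–5 then 11–14, or steps 6–10 then 11–14).

**Three steps most likely to fail**
1. **Step 12, macrocyclic RCM.** The 15-membered para-bridged ring may give oligomers or allyl isomerisation. Fallback: close the ring by intramolecular B-alkyl Suzuki–Miyaura coupling instead. Brominate the diaryl ether at ring B C4, hydroborate a ring A hept-6-en-3-one ketal chain with 9-BBN, cyclise, then deprotect the ketal.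
2. **Step 11, Chan–Lam regioselectivity.** Both phenols of 6 may couple, or couplings may be low-yielding. Fallback: couple mono-phenol 5, which has a single free OH, with 12, then perform the Claisen rearrangement on the diaryl ether, so no regiochemical choice is needed.
3. **Step 4, mCPBA Baeyer–Villiger in the presence of the allyl ether.** Epoxidation of the alkene would compete. Fallback: carry a benzyl ether through this step (3-benzyloxy-2-methoxybenzaldehyde), then hydrogenolyse it and O-allylate to give 5.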